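**Strategy.** The route rests on disconnecting the bond between C2 of the dihydropyranone ring and C1′ of the tetrasubstituted B-ring arene. C2 is the β-carbon of a chromone enone (O1–C2=C3–C4=O) in the oxidised ring, and C1′ lies between two unsubstituted CH positions, so it can carry boron without steric cost. A rhodium-catalysed asymmetric 1,4-addition of the fully elaborated B-ring boronic acid, which already bears the prenyl group and the (R)-silyloxy-isopentenyl chain, to 7-silyloxychromone joins both halves and sets the (2S) stereocentre under ligand control in one operation. The carbinol centre stems from Shi epoxidation of one of two equivalent prenyl groups.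

Key step: step 7

Remark: the target is read as (2S) at the flavanone carbon and (R) at the side-chain carbinol. TBS = tert-butyldimethylsilyl. All three hydroxyl groups are carried as TBS ethers so that one buffered fluoride treatment ends the route.

Step 1
Reactants: 1 4-bromophenol; 2 prenyl bromide (1-bromo-3-methylbut-2-ene, 2.2 equiv)
Product: 4 4-bromo-2,6-bis(3-methylbut-2-en-1-yl)phenol, via mono-prenylphenol 3 (not isolated)
Conditions: NaH (2.2 equiv, two portions), toluene, 0 °C → rt
Reagents that add atoms: none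
Why: Ortho-C-allylation of a sodium phenoxide in a non-polar solvent, where the tight ion pair shields oxygen; with the para position blocked by bromine, both ortho carbons should take a prenyl group in turn.

Step 2
Reactants: 4 4-bromo-2,6-bis(3-methylbut-2-en-1-yl)phenol
Product: 5 tert-butyl[4-bromo-2,6-bis(3-methylbut-2-en-1-yl)phenoxy]dimethylsilane
Conditions: TBSOTf, 2,6-lutidine, CH2Cl2, 0 °C → rt
Reagents that add atoms: tert-butyldimethylsilyl triflate, CC(C)(C)[Si](C)(C)OS(=O)(=O)C(F)(F)F
Why: O-silylation of a hindered phenol with a silyl triflate masks the phenol against oxidation and against attack on the epoxide made next.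

Step 3
Reactants: 5 tert-butyl[4-bromo-2,6-bis(3-methylbut-2-en-1-yl)phenoxy]dimethylsilane
Product: 6 tert-butyl[4-bromo-2-{[(2R)-3,3-dimethyloxiran-2-yl]methyl}-6-(3-methylbut-2-en-1-yl)phenoxy]dimethylsilane
Conditions: D-fructose-derived Shi ketone (30 mol %), Oxone (limiting), K2CO3, Bu4NHSO4, Na2B4O7/Na2EDTA buffer, MeCN–DMM–H2O, 0 °C; stopped at partial conversion, 5 recovered and recycled
Reagents that add atoms: Oxone (potassium peroxymonosulfate), [K+].[O-]S(=O)(=O)OO
Why: Shi asymmetric epoxidation, in which the chiral dioxirane should attack the trisubstituted alkene through a spiro transition state on the face that gives the (R) epoxide carbon; the two prenyl groups are homotopic, so any mono-epoxidation gives the same compound and limiting oxidant holds back the bis-epoxide.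

Step 4
Reactants: 6 tert-butyl[4-bromo-2-{[(2R)-3,3-dimethyloxiran-2-yl]methyl}-6-(3-methylbut-2-en-1-yl)phenoxy]dimethylsilane
Product: 7 5-bromo-2-(TBS-oxy)-1-[(2R)-2-(TBS-oxy)-3-methylbut-3-en-1-yl]-3-(3-methylbut-2-en-1-yl)benzene
Conditions: TBSOTf, 2,6-lutidine, CH2Cl2, −78 → 0 °C
Reagents that add atoms: tert-butyldimethylsilyl triflate, CC(C)(C)[Si](C)(C)OS(=O)(=O)C(F)(F)F
Why: Silyl triflate/amine isomerisation of an epoxide to an allylic silyl ether: O-silylation, opening of the tertiary C–O bond and loss of a methyl proton should give the isopropenyl carbinol ether, and the C–O bond at the stereocentre is untouched, so (R) is retained.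

Step 5
Reactants: 7 5-bromo-2-(TBS-oxy)-1-[(2R)-2-(TBS-oxy)-3-methylbut-3-en-1-yl]-3-(3-methylbut-2-en-1-yl)benzene
Product: 10 {4-(TBS-oxy)-3-[(2R)-2-(TBS-oxy)-3-methylbut-3-en-1-yl]-5-(3-methylbut-2-en-1-yl)phenyl}boronic acid, via aryllithium 8 (not isolated), via lithium triisopropoxyborate 9 (not isolated)
Conditions: n-BuLi, THF, −78 °C; B(OiPr)3, −78 °C → rt; aq. HCl to pH 5–6
Reagents that add atoms: triisopropyl borate, CC(C)OB(OC(C)C)OC(C)C; water, O
Why: Bromine–lithium exchange followed by borylation of the aryllithium and hydrolysis; the lithium sits para to the silyl ether, so no silyl migration to carbon is possible, and the mild work-up should leave both TBS ethers intact.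

Step 6
Reactants: 11 7-hydroxy-4H-chromen-4-one (7-hydroxychromone)
Product: 12 7-(TBS-oxy)-4H-chromen-4-one
Conditions: TBSCl, imidazole, DMF, rt
Reagents that add atoms: tert-butyldimethylsilyl chloride, CC(C)(C)[Si](C)(C)Cl
Why: Standard O-silylation of an acidic phenol, which removes the proton that would otherwise turn the chromone into an unreactive phenoxide in the conjugate addition.

Step 7
Reactants: 10 {4-(TBS-oxy)-3-[(2R)-2-(TBS-oxy)-3-methylbut-3-en-1-yl]-5-(3-methylbut-2-en-1-yl)phenyl}boronic acid (1.0 equiv); 12 7-(TBS-oxy)-4H-chromen-4-one (1.5 equiv)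
Product: 13 (2S)-7-(TBS-oxy)-2-{4-(TBS-oxy)-3-[(2R)-2-(TBS-oxy)-3-methylbut-3-en-1-yl]-5-(3-methylbut-2-en-1-yl)phenyl}-2,3-dihydro-4H-chromen-4-one
Conditions: [Rh(OH)(cod)]2 (cat.), (S)-MeO-F12-BIPHEP (cat.), toluene–H2O, rt → 40 °C, no added base
Reagents that add atoms: none
Why: Hayashi–Miyaura rhodium-catalysed asymmetric 1,4-addition: the aryl group of 10 passes from boron to the Rh(I)–OH complex, the aryl–Rh bond adds across C2=C3 of chromone 12 with the aryl going to C2, and water protonates the resulting oxa-π-allyl rhodium enolate to return Rh–OH and boric acid. The closest known reaction type is the addition of arylboronic acids to chromones under rhodium/electron-poor biaryl-bisphosphine catalysis to give flavanones. No ring is closed. The new C2 stereocentre is set by the chiral ligand alone; the (S)-ligand is expected to give (2S) by analogy with the enone face selection of (S)-biaryl bisphosphines, the antipode would be used if a model reaction shows the opposite sense, and the (R)-carbinol is too remote to bias the outcome. The step needs 1,4- over 1,2-addition and reaction at the chromone C2=C3 bond only, which the conjugated enone secures because aryl–Rh(I) should not insert into the unactivated prenyl and isopropenyl alkenes, while C1′ is unhindered between two CH positions. Base-free conditions near ambient temperature should keep the flavanone from retro-oxa-Michael opening, which would erode the C2 configuration.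

Step 8
Reactants: 13 (2S)-7-(TBS-oxy)-2-{4-(TBS-oxy)-3-[(2R)-2-(TBS-oxy)-3-methylbut-3-en-1-yl]-5-(3-methylbut-2-en-1-yl)phenyl}-2,3-dihydro-4H-chromen-4-one
Product: 14 (2S)-7-hydroxy-2-{4-hydroxy-3-[(2R)-2-hydroxy-3-methylbut-3-en-1-yl]-5-(3-methylbut-2-en-1-yl)phenyl}-2,3-dihydro-4H-chromen-4-one
Conditions: TBAF, AcOH (1:1, excess), THF, 0 °C → rt
Reagents that add atoms: none
Why: Fluoride desilylation of two aryl and one secondary alkyl TBS ether; the acetic acid buffer keeps the medium non-basic so that the flavanone should not open to the chalcone and C2 is not scrambled, and no acid strong enough to cyclise the side chains onto the phenol is present.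

**Compound list**

1 | 4-bromophenol | Oc1ccc(Br)cc1 | starting material
2 | prenyl bromide (1-bromo-3-methylbut-2-ene) | CC(C)=CCBr | starting material
3 | 4-bromo-2-(3-methylbut-2-en-1-yl)phenol (as sodium phenoxide in the flask) | CC(C)=CCc1cc(Br)ccc1O | intermediate (not isolated)
4 | 4-bromo-2,6-bis(3-methylbut-2-en-1-yl)phenol | CC(C)=CCc1cc(Br)cc(CC=C(C)C)c1O | intermediate
5 | tert-butyl[4-bromo-2,6-bis(3-methylbut-2-en-1-yl)phenoxy]dimethylsilane | CC(C)=CCc1cc(Br)cc(CC=C(C)C)c1O[Si](C)(C)C(C)(C)C | intermediate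
6 | tert-butyl[4-bromo-2-{[(2R)-3,3-dimethyloxiran-2-yl]methyl}-6-(3-methylbut-2-en-1-yl)phenoxy]dimethylsilane | CC(C)=CCc1cc(Br)cc(C[C@H]2OC2(C)C)c1O[Si](C)(C)C(C)(C)C | intermediate
7 | 5-bromo-2-(TBS-oxy)-1-[(2R)-2-(TBS-oxy)-3-methylbut-3-en-1-yl]-3-(3-methylbut-2-en-1-yl)benzene | C=C(C)[C@H](O[Si](C)(C)C(C)(C)C)Cc1cc(Br)cc(CC=C(C)C)c1O[Si](C)(C)C(C)(C)C | intermediate
8 | aryllithium from 7 (lithium in place of bromine) | C=C(C)[C@H](O[Si](C)(C)C(C)(C)C)Cc1cc([Li])cc(CC=C(C)C)c1O[Si](C)(C)C(C)(C)C | intermediate (not isolated)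
9 | lithium aryl(triisopropoxy)borate from 8 | [Li+].C=C(C)[C@H](O[Si](C)(C)C(C)(C)C)Cc1cc([B-](OC(C)C)(OC(C)C)OC(C)C)cc(CC=C(C)C)c1O[Si](C)(C)C(C)(C)C | intermediate (not isolated)
10 | {4-(TBS-oxy)-3-[(2R)-2-(TBS-oxy)-3-methylbut-3-en-1-yl]-5-(3-methylbut-2-en-1-yl)phenyl}boronic acid | C=C(C)[C@H](O[Si](C)(C)C(C)(C)C)Cc1cc(B(O)O)cc(CC=C(C)C)c1O[Si](C)(C)C(C)(C)C | intermediate
11 | 7-hydroxy-4H-chromen-4-one | O=c1ccoc2cc(O)ccc12 | starting material
12 | 7-(TBS-oxy)-4H-chromen-4-one | CC(C)(C)[Si](C)(C)Oc1ccc2c(c1)occc2=O | intermediate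
13 | (2S)-7-(TBS-oxy)-2-{4-(TBS-oxy)-3-[(2R)-2-(TBS-oxy)-3-methylbut-3-en-1-yl]-5-(3-methylbut-2-en-1-yl)phenyl}-2,3-dihydro-4H-chromen-4-one | C=C(C)[C@H](O[Si](C)(C)C(C)(C)C)Cc1cc([C@@H]2CC(=O)c3ccc(O[Si](C)(C)C(C)(C)C)cc3O2)cc(CC=C(C)C)c1O[Si](C)(C)C(C)(C)C | intermediate
14 | (2S)-7-hydroxy-2-{4-hydroxy-3-[(2R)-2-hydroxy-3-methylbut-3-en-1-yl]-5-(3-methylbut-2-en-1-yl)phenyl}-2,3-dihydro-4H-chromen-4-one | C=C(C)[C@H](O)Cc1cc([C@@H]2CC(=O)c3ccc(O)cc3O2)cc(CC=C(C)C)c1O | target

**Step count.** Total: 8 steps. Longest linear sequence: 7 steps (1, 2, 3, 4, 5, 7, 8); step 6 is a one-step branch.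

**Steps most likely to fail**

Step 7 (key step). Transmetalation of the electron-rich boronic acid may be slower than its protodeboronation, the face selection on the chromone may be incomplete, or the product may open by retro-oxa-Michael reaction and lose configuration at C2. The fallback separates bond formation from stereocontrol. It sets out from 10 and 12, which are joined with an achiral cationic Pd(II) catalyst (Pd(OCOCF3)2, 2,2′-bipyridine, NH4PF6, H2O, ClCH2CH2Cl, 60 °C) to give the C2-epimeric mixture of the tris-silyl flavanone F1. Kinetic resolution by asymmetric transfer hydrogenation (RuCl[(R,R)-TsDPEN](p-cymene), HCO2H/Et3N, rt) should then reduce the (2R) epimer faster, with hydride delivered anti to the aryl group, to the cis-(2R,4R)-flavan-4-ol F2. The unreduced (2S) ketone is separated by chromatography, and the route is rejoined at 13.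

Step 3. Over-oxidation to the bis-epoxide and incomplete conversion are inherent in the mono-epoxidation of two equivalent alkenes, and separation may be laborious. The fallback introduces the two side chains one after the other. It sets out from 1, which with one equivalent each of NaH and 2 in toluene gives 3, here isolated. Silylation (TBSCl, imidazole, DMF) should give the mono-prenyl aryl silyl ether F3, and Shi epoxidation to full conversion the (R)-epoxide F4. TBSOTf/2,6-lutidine should convert F4 into the bis-silyl ether F5, and K2CO3 in MeOH should cleave only the aryl silyl ether to give the phenol F6. Ortho-C-prenylation of its sodium phenoxide with 2 in toluene should give the 2,6-disubstituted phenol F7, and silylation with TBSOTf/2,6-lutidine rejoins the route at 7.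

Step 4. The silylated epoxide may ionise and then undergo a hydride shift to the ketone, or the tertiary cation may be captured by the neighbouring aryl silyl ether oxygen to form a chroman, instead of losing a methyl proton. The fallback avoids a cationic intermediate. It sets out from 6, which with diethylaluminium 2,2,6,6-tetramethylpiperidide (from Et2AlCl and LiTMP, toluene, 0 °C) should undergo a concerted syn-elimination to the free (R)-allylic alcohol F8. Silylation (TBSCl, imidazole, DMF) rejoins the route at 7.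

**Further compounds**

F1 | step 7 | C2-epimeric mixture (2RS) of the tris-silyl flavanone 13 | C=C(C)[C@H](O[Si](C)(C)C(C)(C)C)Cc1cc(C2CC(=O)c3ccc(O[Si](C)(C)C(C)(C)C)cc3O2)cc(CC=C(C)C)c1O[Si](C)(C)C(C)(C)C
F2 | step 7 | cis-(2R,4R)-flavan-4-ol from reduction of the (2R) epimer of 13 | C=C(C)[C@H](O[Si](C)(C)C(C)(C)C)Cc1cc([C@H]2C[C@@H](O)c3ccc(O[Si](C)(C)C(C)(C)C)cc3O2)cc(CC=C(C)C)c1O[Si](C)(C)C(C)(C)C
F3 | step 3 | tert-butyl[4-bromo-2-(3-methylbut-2-en-1-yl)phenoxy]dimethylsilane | CC(C)=CCc1cc(Br)ccc1O[Si](C)(C)C(C)(C)C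
F4 | step 3 | tert-butyl[4-bromo-2-{[(2R)-3,3-dimethyloxiran-2-yl]methyl}phenoxy]dimethylsilane | CC(C)(C)[Si](C)(C)Oc1ccc(Br)cc1C[C@H]1OC1(C)C
F5 | step 3 | 4-bromo-1-(TBS-oxy)-2-[(2R)-2-(TBS-oxy)-3-methylbut-3-en-1-yl]benzene | C=C(C)[C@H](O[Si](C)(C)C(C)(C)C)Cc1cc(Br)ccc1O[Si](C)(C)C(C)(C)C
F6 | step 3 | 4-bromo-2-[(2R)-2-(TBS-oxy)-3-methylbut-3-en-1-yl]phenol | C=C(C)[C@H](O[Si](C)(C)C(C)(C)C)Cc1cc(Br)ccc1O
F7 | step 3 | 4-bromo-2-[(2R)-2-(TBS-oxy)-3-methylbut-3-en-1-yl]-6-(3-methylbut-2-en-1-yl)phenol | C=C(C)[C@H](O[Si](C)(C)C(C)(C)C)Cc1cc(Br)cc(CC=C(C)C)c1O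
F8 | step 4 | (2R)-1-[5-bromo-2-(TBS-oxy)-3-(3-methylbut-2-en-1-yl)phenyl]-3-methylbut-3-en-2-ol | C=C(C)[C@H](O)Cc1cc(Br)cc(CC=C(C)C)c1O[Si](C)(C)C(C)(C)C
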